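## Retrosynthetic overview

1. Labels: ring carbons C1–C11 follow the target SMILES after the angelate oxygen (C1 O-angelate, C2 O-isovalerate, C3 OH, C4 CMe2, C5 H, C6 H, C7 H/Me, C8 H2, C9 C=O, C10 H, C11 Me). Rings: cyclobutane C5–C6–C11–C10, six-membered ring C5–C6–C7–C8–C9–C10, seven-membered ring C1–C2–C3–C4–C5–C10–C11.
2. Feature carrying the strategy: ketone carbon C9 lies in the bridge C7–C8–C9 over the cyclobutane and, in an open-chain dienoic acid, is the allylic carbon cis to the C11 methyl on the C10=C11 alkene. A temporary (S)-carbinol there fixes the face of cyclobutane formation, then directs H2 to C7 and C5, and is oxidised to the ketone at the end.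
3. Esters come off last (C2 isovalerate from the C2,C3-diol; C1 angelate from C1-OH of a C2,C3-acetonide). The triol comes from the C2=C3 cycloheptene (allylic oxidation at C1, reagent-controlled enone reduction, osmylation anti to C1-OH), and the cycloheptene from a C2,C3-dialdehyde by McMurry coupling.
4. C3–C4 is attached to C5 by olefination of the cyclobutanone, hydroxyl-directed hydrogenation (C5, C7) and C4 methylation. The bicyclo[3.1.1]heptan-6-one comes from an intramolecular vinylketene–alkene [2+2] (bonds C5–C10 and C6–C11) of a (5S)-5-silyloxy-3,7-dimethylnona-2,6-dienoic acid, itself made by enantioselective vinylogous aldol of an enal (C9, C10, C11, C1, C2; from but-3-yn-1-ol) with the dienol ether of methyl 3-methylbut-2-enoate (C5–C8).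
5. Ring order: cyclobutane and six-membered ring together (step 8), seven-membered ring last (step 17).

Key step: step 8

Assumption (chemistry): the (S,S) antipode of the bisphosphoramide is taken to send the dienol ether to the Si face of enal 6 (5S); if MTPA-ester analysis of 10 showed the opposite sense, the other antipode would be used. The (S)-oxazaborolidine in step 20 is chosen on the premise that quaternary C11 is the larger carbonyl substituent.

Remark: geometry mixtures at C5=C4 (18, 19) and epimer mixtures at C4 (20, 21) and C1 (28) are carried on, because these centres later become quaternary or trigonal.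

## Route

Step 1
Reactants: 1 but-3-yn-1-ol
Product: 3 4-methoxybenzyl but-3-yn-1-yl ether, via sodium but-3-yn-1-olate 2 (not isolated)
Conditions: NaH, THF/DMF, 0 °C; then 4-methoxybenzyl chloride, Bu4NI (cat.), 0 °C → rt
Reagents that add atoms: 4-methoxybenzyl chloride COc1ccc(CCl)cc1
Why: Williamson ether synthesis of the primary alkoxide with a benzylic chloride under iodide catalysis; no stereocentre is involved.

Step 2
Reactants: 3 4-methoxybenzyl but-3-yn-1-yl ether
Product: 5 (2E)-5-(4-methoxybenzyloxy)-3-methylpent-2-en-1-ol, via alkenyldimethylalane 4 (not isolated)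
Conditions: AlMe3 (2.5 equiv), Cp2ZrCl2 (0.25 equiv), CH2Cl2, 0 °C → rt; then (CH2O)n, 0 °C → rt; aq. potassium sodium tartrate
Reagents that add atoms: trimethylaluminium C[Al](C)C (the C11 methyl); paraformaldehyde, as formaldehyde C=O (C9 and its oxygen)
Why: Zirconium-catalysed syn carboalumination (Negishi) puts methyl on the internal and aluminium on the terminal alkyne carbon, and the alkenyl–aluminium bond adds to formaldehyde with retention, so the E allylic alcohol should carry CH2OH cis to the methyl group.

Step 3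
Reactants: 5 (2E)-5-(4-methoxybenzyloxy)-3-methylpent-2-en-1-ol
Product: 6 (2E)-5-(4-methoxybenzyloxy)-3-methylpent-2-enal
Conditions: MnO2 (excess), CH2Cl2, rt
Reagents that add atoms: none
Why: Allylic alcohol oxidation with MnO2 is selective for the allylic carbinol and should leave the PMB ether and the alkene geometry untouched.

Step 4
Reactants: 7 methyl 3-methylbut-2-enoate
Product: 9 tert-butyl[(1-methoxy-3-methylbuta-1,3-dien-1-yl)oxy]dimethylsilane, via lithium dienolate 8 (not isolated)
Conditions: LiN(i-Pr)2, THF, −78 °C; then TBSCl, DMPU, −78 °C → rt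
Reagents that add atoms: tert-butyldimethylsilyl chloride CC(C)(C)[Si](C)(C)Cl
Why: Kinetic γ-deprotonation of the enoate gives the extended dienolate, which is silylated on oxygen; the geometry at the ketene acetal carbon is immaterial.

Step 5
Reactants: 6 (2E)-5-(4-methoxybenzyloxy)-3-methylpent-2-enal; 9 tert-butyl[(1-methoxy-3-methylbuta-1,3-dien-1-yl)oxy]dimethylsilane
Product: 10 methyl (2E,5S,6E)-5-hydroxy-9-(4-methoxybenzyloxy)-3,7-dimethylnona-2,6-dienoate
Conditions: SiCl4 (1.1 equiv), (S,S)-bisphosphoramide [pentane-1,5-diylbis(methylamino)-linked bis-phosphoramide of N,N'-dimethyl-1,1'-binaphthyl-2,2'-diamine] (5 mol%), i-Pr2NEt (10 mol%), CH2Cl2, −78 °C; sat. aq. NaHCO3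
Reagents that add atoms: none
Why: Catalytic enantioselective vinylogous Mukaiyama aldol (chiral Lewis base activation of SiCl4) at the γ carbon of 9; the catalyst antipode that exposes the Si face of the formyl group sets the carbinol (C9 of the target) as 5S.

Step 6
Reactants: 10 methyl (2E,5S,6E)-5-hydroxy-9-(4-methoxybenzyloxy)-3,7-dimethylnona-2,6-dienoate
Product: 11 methyl (2E,5S,6E)-5-(tert-butyldimethylsilyloxy)-9-(4-methoxybenzyloxy)-3,7-dimethylnona-2,6-dienoate
Conditions: TBSCl, imidazole, DMF, rt
Reagents that add atoms: tert-butyldimethylsilyl chloride CC(C)(C)[Si](C)(C)Cl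
Why: Standard silylation of the secondary allylic alcohol; the stereocentre is not touched.

Step 7
Reactants: 11 methyl (2E,5S,6E)-5-(tert-butyldimethylsilyloxy)-9-(4-methoxybenzyloxy)-3,7-dimethylnona-2,6-dienoate
Product: 12 (2E,5S,6E)-5-(tert-butyldimethylsilyloxy)-9-(4-methoxybenzyloxy)-3,7-dimethylnona-2,6-dienoic acid
Conditions: LiOH·H2O, THF/MeOH/H2O, 40 °C; then 1 M HCl to pH 4, 0 °C
Reagents that add atoms: lithium hydroxide [Li+].[OH-] (one carboxyl oxygen)
Why: Ester saponification, to which the silyl ether, the PMB ether and both alkenes are inert; any E/Z drift of the enoate is harmless for step 8.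

Step 8
Reactants: 12 (2E,5S,6E)-5-(tert-butyldimethylsilyloxy)-9-(4-methoxybenzyloxy)-3,7-dimethylnona-2,6-dienoic acid
Product: 15 (9S)-4-(tert-butyldimethylsilyloxy)-7-[2-(4-methoxybenzyloxy)ethyl]-7-methyl-2-methylidenebicyclo[3.1.1]heptan-6-one, via dienoyl chloride 13 (not isolated), via vinylketene 14 (not isolated)
Conditions: 1-chloro-N,N,2-trimethylprop-1-en-1-amine, CH2Cl2, 0 °C → rt; concentrate; then slow addition (8 h) to Et3N (5 equiv), toluene, 110 °C, final 0.005 M
Reagents that add atoms: none
Why: Et3N removes HCl from dienoyl chloride 13 across the C7 methyl to give the cross-conjugated vinylketene 14, whose electrophilic carbon C5 bonds to the less substituted alkene carbon C10 while the positive charge building at tertiary C11 collapses onto C6, an asynchronous thermal [2+2] that is suprafacial on the alkene. The closest known reaction type is the intramolecular cycloaddition of vinylketenes made from 3-methylalka-2,6-dienoyl chlorides and Et3N, which gives 7,7-disubstituted 2-methylidenebicyclo[3.1.1]heptan-6-ones. The six-membered ring C5–C6–C7–C8–C9–C10 closes in the bridged mode by the first bond C5–C10 across the three-atom tether C7–C8–C9, and the cyclobutane C5–C6–C11–C10 closes by the second bond C6–C11. C11 is fixed by the E geometry of the alkene (its methyl, cis to C9, ends syn to the C7–C9 bridge and the C1 chain anti), C6 and C10 are tied to C11 by the bridged geometry, and the absolute sense of all three is relayed from C9. The step needs one face of the C10=C11 alkene: allylic 1,3-strain with the cis C11 methyl keeps C9–H next to that methyl, so the tether carbon C8 and the silyloxy group lie on opposite faces and the ketene adds anti to the silyloxy group, which also keeps the C–O bond out of conjugation with the reacting π bond and avoids a clash between the silyloxy group and the C11 methyl in the product, leaving the oxygen on the C5 side; this facial control is a conformational prediction for the new substrate. Chemoselectivity is secured because the trisubstituted alkene is the only ketenophile (PMB ether, arene and silyl ether are inert) and high dilution suppresses ketene dimerisation.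

Step 9
Reactants: 15 (9S)-4-(tert-butyldimethylsilyloxy)-7-[2-(4-methoxybenzyloxy)ethyl]-7-methyl-2-methylidenebicyclo[3.1.1]heptan-6-one; 16 triethyl 2-phosphonopropionate
Product: 18 ethyl 2-(bicyclo[3.1.1]heptan-6-ylidene)propanoate with exocyclic C5=C4 (E/Z mixture; other groups as in 15), via sodium phosphonate carbanion 17 (not isolated)
Conditions: 16, NaH, THF, 0 °C; then 15, 0 °C → 65 °C
Reagents that add atoms: none
Why: Horner–Wadsworth–Emmons olefination of a strain-activated cyclobutanone that cannot enolise (both α-carbons are bridgeheads), giving the tetrasubstituted C5=C4 enoate whose two geometries converge in step 13.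

Step 10
Reactants: 18 exocyclic C5=C4 enoate with C9-OTBS
Product: 19 exocyclic C5=C4 enoate with free C9-OH (9S; hydroxyl on the C5 side)
Conditions: Bu4NF, THF, 0 °C → rt; H2O
Reagents that add atoms: none
Why: Fluoride-mediated desilylation uncovers the directing hydroxyl, while the ester, the PMB ether and both alkenes are inert.

Step 11
Reactants: 19 exocyclic C5=C4 enoate with free C9-OH
Product: 20 ethyl 2-substituted propanoate with C7 and C5 saturated (C7 methyl toward C11; C5–H syn to the C7–C9 bridge; C4 epimer mixture; C9-OH)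
Conditions: H2 (up to 30 bar), [Ir(cod)(PCy3)(py)]PF6 (10 mol%), CH2Cl2, rt
Reagents that add atoms: none
Why: Hydroxyl-directed homogeneous hydrogenation, in which the cationic iridium catalyst bound to C9-OH delivers H2 to the homoallylic C7=CH2 and C5=C4 alkenes from the hydroxyl face, setting C7 (methyl toward C11) and C5 (hydrogen syn to the bridge, C4 anti); the opposite faces are in addition shielded by the C11 methyl and the C1 chain.

Step 12
Reactants: 20 saturated hydroxy ester
Product: 21 saturated ester with C9-OTBS (C4 epimer mixture)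
Conditions: TBSOTf, 2,6-lutidine, CH2Cl2, −78 → 0 °C
Reagents that add atoms: tert-butyldimethylsilyl trifluoromethanesulfonate CC(C)(C)[Si](C)(C)OS(=O)(=O)C(F)(F)F
Why: Silylation of the secondary alcohol with the silyl triflate protects C9 against the base, hydride and oxidants of the following steps.

Step 13
Reactants: 21 saturated ester with C9-OTBS
Product: 23 ethyl 2-methyl-2-substituted propanoate (C4 gem-dimethyl), via lithium ester enolate 22 (not isolated)
Conditions: LiN(i-Pr)2, THF, −78 → −40 °C; then MeI, DMPU, −78 → 0 °C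
Reagents that add atoms: iodomethane CI
Why: Ester enolate alkylation with iodomethane makes C4 quaternary and removes the C4 epimer mixture.

Step 14
Reactants: 23 gem-dimethyl ester with PMB ether
Product: 24 gem-dimethyl ester with free C2-OH
Conditions: DDQ, CH2Cl2/pH 7 phosphate buffer, 0 °C → rt
Reagents that add atoms: none
Why: Oxidative PMB cleavage by DDQ (hydride abstraction from the electron-rich benzylic ether, then hydrolysis) spares the silyl ether and the ester.

Step 15
Reactants: 24 gem-dimethyl ester with free C2-OH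
Product: 25 C2,C3-diol (2-hydroxyethyl on C11; 1-hydroxy-2-methylpropan-2-yl on C5)
Conditions: LiAlH4, THF, 0 → 40 °C; H2O/aq. NaOH
Reagents that add atoms: none
Why: Hydride reduction of the hindered α-quaternary ester with LiAlH4 gives the neopentyl alcohol; the secondary silyl ether is stable.

Step 16
Reactants: 25 C2,C3-diol
Product: 26 C2,C3-dialdehyde
Conditions: (COCl)2, DMSO, CH2Cl2, −78 °C; Et3N, −78 → −20 °C
Reagents that add atoms: none
Why: Swern oxidation of both primary alcohols; the C3 aldehyde has no α-hydrogen and the cold work-up limits aldol reaction of the C2 aldehyde.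

Step 17
Reactants: 26 C2,C3-dialdehyde
Product: 27 tricyclic cycloheptene (C2=C3) with C9-OTBS
Conditions: TiCl3(DME)1.5, Zn–Cu couple, DME, reflux; 26 added over 30 h (final ≤0.005 M)
Reagents that add atoms: none
Why: McMurry reductive coupling joins the two formyl carbons through a titanium pinacolate and deoxygenates it to the cis C2=C3 alkene, closing the seven-membered ring, whose nearly eclipsed C1–C2–C3–C4 bridge accommodates a cis alkene; high dilution disfavours intermolecular coupling.

Step 18
Reactants: 27 tricyclic cycloheptene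
Product: 28 C1 allylic alcohol (C1 epimer mixture)
Conditions: SeO2 (0.5 equiv), t-BuOOH (3 equiv), CH2Cl2, rt → 40 °C
Reagents that add atoms: selenium dioxide O=[Se]=O (oxygen carrier); tert-butyl hydroperoxide CC(C)(C)OO (terminal oxygen source)
Why: Riley allylic oxidation (ene reaction at C3 with transfer of a C1 hydrogen, then [2,3]-sigmatropic shift) returns the alkene to C2=C3 and places oxygen on C1, the only allylic CH2 because C4 is quaternary; the C1 configuration is irrelevant here.

Step 19
Reactants: 28 C1 allylic alcohol (epimer mixture)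
Product: 29 C1 enone (C1=O conjugated with C2=C3)
Conditions: Dess–Martin periodinane, NaHCO3, CH2Cl2, rt
Reagents that add atoms: none
Why: Dess–Martin oxidation converts both C1 epimers into one enone under buffered conditions that spare the silyl ether.

Step 20
Reactants: 29 C1 enone
Product: 30 C1 allylic alcohol with the hydroxyl on the C10 side
Conditions: (S)-2-methyl-CBS-oxazaborolidine (0.5 equiv), BH3·THF, THF, −40 °C; MeOH
Reagents that add atoms: none
Why: Corey–Bakshi–Shibata reduction under reagent control, needed because the core is nearly mirror-symmetric around C1; with quaternary C11 as the large and the C2=C3 alkene as the small substituent, the (S)-catalyst should deliver hydride from the C6 side and place the hydroxyl on the C10 side.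

Step 21
Reactants: 30 C1 allylic alcohol
Product: 31 C1,C2,C3-triol (C1-OH on the C10 side; C2-OH and C3-OH cis on the C6 side) with C9-OTBS
Conditions: OsO4 (5 mol%), NMO, acetone/H2O, rt
Reagents that add atoms: osmium tetroxide O=[Os](=O)(=O)=O (oxygen carrier); 4-methylmorpholine N-oxide C[N+]1([O-])CCOCC1 (reoxidant)
Why: Upjohn dihydroxylation adds both oxygens syn to the face of C2=C3 anti to the allylic C1 hydroxyl (the empirical anti rule for osmylation of allylic alcohols), giving the cis C2,C3-diol trans to C1-OH.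

Step 22
Reactants: 31 C1,C2,C3-triol
Product: 32 C2,C3-acetonide with free C1-OH
Conditions: 2,2-dimethoxypropane, PPTS (cat.), acetone, rt
Reagents that add atoms: 2,2-dimethoxypropane COC(C)(C)OC
Why: Acid-catalysed ketal exchange under thermodynamic control selects the cis C2,C3-diol (cis-fused dioxolane) over the trans C1,C2 pair and leaves C1-OH free.

Step 23
Reactants: 32 C2,C3-acetonide with free C1-OH; 33 angelic acid
Product: 35 C1 angelate of the C2,C3-acetonide with C9-OTBS, via angelic 2,4,6-trichlorobenzoic anhydride 34 (not isolated)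
Conditions: 33, 2,4,6-trichlorobenzoyl chloride, Et3N, toluene, rt; then 32, toluene, 80 °C
Reagents that add atoms: none
Why: Yamaguchi-type esterification through the mixed anhydride without a nucleophilic catalyst, conditions under which the Z geometry of the angelate should be retained.

Step 24
Reactants: 35 C1 angelate with C9-OTBS
Product: 36 C1 angelate with free C9-OH
Conditions: Bu4NF, AcOH (1:1), THF, rt → 40 °C
Reagents that add atoms: none
Why: Buffered fluoride desilylation frees C9-OH while the acetic acid keeps the medium non-basic, so the angelate should neither isomerise nor be cleaved.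

Step 25
Reactants: 36 C1 angelate with free C9-OH
Product: 37 C1 angelate C2,C3-acetonide C9 ketone
Conditions: Dess–Martin periodinane, NaHCO3, CH2Cl2, rt
Reagents that add atoms: none
Why: Dess–Martin oxidation turns the sacrificial C9 carbinol into the target ketone; no epimerisable centre is adjacent (C10 is a bridgehead).

Step 26
Reactants: 37 C1 angelate C2,C3-acetonide C9 ketone
Product: 38 C1 angelate C2,C3-diol C9 ketone
Conditions: AcOH/H2O (4:1), 40 °C
Reagents that add atoms: none
Why: Mild acidic hydrolysis of the isopropylidene ketal, to which the ester and the ketone are stable.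

Step 27
Reactants: 38 C1 angelate C2,C3-diol C9 ketone; 39 isovaleric anhydride
Product: 40 target CNP0323312.1
Conditions: 39 (1.1 equiv), DMAP (cat.), pyridine, CH2Cl2, −40 → −20 °C
Reagents that add atoms: none
Why: Kinetically controlled DMAP-catalysed acylation should take the less hindered C2-OH, whereas the neopentylic C3-OH next to C4 stays free.

## Compound list

1 | but-3-yn-1-ol | C#CCCO | starting material
2 | sodium but-3-yn-1-olate | C#CCC[O-].[Na+] | intermediate (not isolated)
3 | 4-methoxybenzyl but-3-yn-1-yl ether | C#CCCOCc1ccc(OC)cc1 | intermediate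
4 | dimethyl[(1E)-4-(4-methoxybenzyloxy)-2-methylbut-1-en-1-yl]alane (Al cis to the methyl) | C[Al](C)/C=C(\C)CCOCc1ccc(OC)cc1 | intermediate (not isolated)
5 | (2E)-5-(4-methoxybenzyloxy)-3-methylpent-2-en-1-ol | OC/C=C(\C)CCOCc1ccc(OC)cc1 | intermediate
6 | (2E)-5-(4-methoxybenzyloxy)-3-methylpent-2-enal | O=C/C=C(\C)CCOCc1ccc(OC)cc1 | intermediate
7 | methyl 3-methylbut-2-enoate | COC(=O)C=C(C)C | starting material
8 | lithium 1-methoxy-3-methylbuta-1,3-dien-1-olate | CO/C([O-])=C/C(C)=C.[Li+] | intermediate (not isolated)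
9 | tert-butyl{[(1Z)-1-methoxy-3-methylbuta-1,3-dien-1-yl]oxy}dimethylsilane | CO/C(O[Si](C)(C)C(C)(C)C)=C/C(C)=C | intermediate
10 | methyl (2E,5S,6E)-5-hydroxy-9-(4-methoxybenzyloxy)-3,7-dimethylnona-2,6-dienoate | COC(=O)/C=C(\C)C[C@H](O)/C=C(\C)CCOCc1ccc(OC)cc1 | intermediate
11 | methyl (2E,5S,6E)-5-(tert-butyldimethylsilyloxy)-9-(4-methoxybenzyloxy)-3,7-dimethylnona-2,6-dienoate | COC(=O)/C=C(\C)C[C@H](O[Si](C)(C)C(C)(C)C)/C=C(\C)CCOCc1ccc(OC)cc1 | intermediate
12 | (2E,5S,6E)-5-(tert-butyldimethylsilyloxy)-9-(4-methoxybenzyloxy)-3,7-dimethylnona-2,6-dienoic acid | OC(=O)/C=C(\C)C[C@H](O[Si](C)(C)C(C)(C)C)/C=C(\C)CCOCc1ccc(OC)cc1 | intermediate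
13 | (2E,5S,6E)-5-(tert-butyldimethylsilyloxy)-9-(4-methoxybenzyloxy)-3,7-dimethylnona-2,6-dienoyl chloride | ClC(=O)/C=C(\C)C[C@H](O[Si](C)(C)C(C)(C)C)/C=C(\C)CCOCc1ccc(OC)cc1 | intermediate (not isolated)
14 | (5S,6E)-5-(tert-butyldimethylsilyloxy)-9-(4-methoxybenzyloxy)-7-methyl-3-methylidenenona-1,6-dien-1-one (vinylketene) | O=C=CC(=C)C[C@H](O[Si](C)(C)C(C)(C)C)/C=C(\C)CCOCc1ccc(OC)cc1 | intermediate (not isolated)
15 | (9S)-4-(tert-butyldimethylsilyloxy)-7-[2-(4-methoxybenzyloxy)ethyl]-7-methyl-2-methylidenebicyclo[3.1.1]heptan-6-one; C5 ketone bridge, C6/C10 bridgeheads, C7(=CH2)–C8–C9 bridge, C11 bridge; OTBS on the C5 side, C11 methyl syn to the C7–C9 bridge, C1–C2 chain anti | O=C1[C@@H]2C(=C)C[C@H](O[Si](C)(C)C(C)(C)C)[C@H]1[C@@]2(CCOCc3ccc(OC)cc3)C | intermediate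
16 | triethyl 2-phosphonopropionate | CCOC(=O)C(C)P(=O)(OCC)OCC | starting material
17 | sodium salt of the carbanion of 16 | CCOC(=O)[C-](C)P(=O)(OCC)OCC.[Na+] | intermediate (not isolated)
18 | ethyl 2-ylidenepropanoate of 15: exocyclic C5=C4(CH3)CO2Et, E/Z mixture, C9-OTBS | CCOC(=O)C(C)=C1[C@@H]2C(=C)C[C@H](O[Si](C)(C)C(C)(C)C)[C@H]1[C@@]2(CCOCc3ccc(OC)cc3)C | intermediate
19 | C9 alcohol of 18 (9S, hydroxyl on the C5 side) | CCOC(=O)C(C)=C1[C@@H]2C(=C)C[C@H](O)[C@H]1[C@@]2(CCOCc3ccc(OC)cc3)C | intermediate
20 | saturated hydroxy ester: C7 methyl toward C11, C5–H syn to the C7–C9 bridge, C4 epimer mixture, C9-OH | CCOC(=O)C(C)[C@H]1[C@@H]2[C@@H](C)C[C@H](O)[C@H]1[C@@]2(CCOCc3ccc(OC)cc3)C | intermediate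
21 | C9 tert-butyldimethylsilyl ether of 20 | CCOC(=O)C(C)[C@H]1[C@@H]2[C@@H](C)C[C@H](O[Si](C)(C)C(C)(C)C)[C@H]1[C@@]2(CCOCc3ccc(OC)cc3)C | intermediate
22 | lithium enolate of ester 21 | CCOC([O-])=C(C)[C@H]1[C@@H]2[C@@H](C)C[C@H](O[Si](C)(C)C(C)(C)C)[C@H]1[C@@]2(CCOCc3ccc(OC)cc3)C.[Li+] | intermediate (not isolated)
23 | gem-dimethyl ester: C4(CH3)2–CO2Et on C5, C9-OTBS, PMB ether on C2 | CCOC(=O)C(C)(C)[C@H]1[C@@H]2[C@@H](C)C[C@H](O[Si](C)(C)C(C)(C)C)[C@H]1[C@@]2(CCOCc3ccc(OC)cc3)C | intermediate
24 | gem-dimethyl ester with free C2-OH | CCOC(=O)C(C)(C)[C@H]1[C@@H]2[C@@H](C)C[C@H](O[Si](C)(C)C(C)(C)C)[C@H]1[C@@]2(CCO)C | intermediate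
25 | C2,C3-diol | OCC(C)(C)[C@H]1[C@@H]2[C@@H](C)C[C@H](O[Si](C)(C)C(C)(C)C)[C@H]1[C@@]2(CCO)C | intermediate
26 | C2,C3-dialdehyde | O=CC(C)(C)[C@H]1[C@@H]2[C@@H](C)C[C@H](O[Si](C)(C)C(C)(C)C)[C@H]1[C@@]2(CC=O)C | intermediate
27 | tricyclic cycloheptene (C2=C3) with C9-OTBS | C1C=CC(C)(C)[C@H]2[C@@H]3[C@@H](C)C[C@H](O[Si](C)(C)C(C)(C)C)[C@H]2[C@@]31C | intermediate
28 | C1 allylic alcohol, C1 epimer mixture | OC1C=CC(C)(C)[C@H]2[C@@H]3[C@@H](C)C[C@H](O[Si](C)(C)C(C)(C)C)[C@H]2[C@@]31C | intermediate
29 | C1 enone | O=C1C=CC(C)(C)[C@H]2[C@@H]3[C@@H](C)C[C@H](O[Si](C)(C)C(C)(C)C)[C@H]2[C@@]31C | intermediate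
30 | C1 allylic alcohol, hydroxyl on the C10 side | O[C@@H]1C=CC(C)(C)[C@H]2[C@@H]3[C@@H](C)C[C@H](O[Si](C)(C)C(C)(C)C)[C@H]2[C@@]31C | intermediate
31 | C1,C2,C3-triol (C1-OH on the C10 side; C2-OH and C3-OH on the C6 side), C9-OTBS | O[C@@H]1[C@@H](O)[C@@H](O)C(C)(C)[C@H]2[C@@H]3[C@@H](C)C[C@H](O[Si](C)(C)C(C)(C)C)[C@H]2[C@@]31C | intermediate
32 | C2,C3-acetonide (2,2-dimethyl-1,3-dioxolane) with free C1-OH, C9-OTBS | O[C@@H]1[C@@H](OC(C)(C)O4)[C@@H]4C(C)(C)[C@H]2[C@@H]3[C@@H](C)C[C@H](O[Si](C)(C)C(C)(C)C)[C@H]2[C@@]31C | intermediate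
33 | angelic acid, (2Z)-2-methylbut-2-enoic acid | C/C=C(/C)C(=O)O | starting material
34 | angelic 2,4,6-trichlorobenzoic anhydride | C/C=C(/C)C(=O)OC(=O)c1c(Cl)cc(Cl)cc1Cl | intermediate (not isolated)
35 | C1 angelate of 32 (C9-OTBS) | C/C=C(/C)C(=O)O[C@@H]1[C@@H](OC(C)(C)O4)[C@@H]4C(C)(C)[C@H]2[C@@H]3[C@@H](C)C[C@H](O[Si](C)(C)C(C)(C)C)[C@H]2[C@@]31C | intermediate
36 | C1 angelate, C2,C3-acetonide, free C9-OH | C/C=C(/C)C(=O)O[C@@H]1[C@@H](OC(C)(C)O4)[C@@H]4C(C)(C)[C@H]2[C@@H]3[C@@H](C)C[C@H](O)[C@H]2[C@@]31C | intermediate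
37 | C1 angelate, C2,C3-acetonide, C9 ketone | C/C=C(/C)C(=O)O[C@@H]1[C@@H](OC(C)(C)O4)[C@@H]4C(C)(C)[C@H]2[C@@H]3[C@@H](C)CC(=O)[C@H]2[C@@]31C | intermediate
38 | C1 angelate, C2,C3-diol, C9 ketone | C/C=C(/C)C(=O)O[C@@H]1[C@@H](O)[C@@H](O)C(C)(C)[C@H]2[C@@H]3[C@@H](C)CC(=O)[C@H]2[C@@]31C | intermediate
39 | isovaleric anhydride (3-methylbutanoic anhydride) | CC(C)CC(=O)OC(=O)CC(C)C | starting material
40 | CNP0323312.1: C1 angelate, C2 isovalerate, C3-OH, C9 ketone | C/C=C(/C)C(=O)O[C@@H]1[C@@H](OC(=O)CC(C)C)[C@@H](O)C(C)(C)[C@H]2[C@@H]3[C@@H](C)CC(=O)[C@H]2[C@@]31C | target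

## Step count and risks

Total step count: 27. Longest linear sequence: 26 steps (1 to 40 through steps 1–3 and 5–27; step 4 is the side branch).

Steps most likely to fail:

1. Step 8. The ketene may add to both faces of the C10=C11 alkene at 110 °C if the conformational bias from the C9 silyloxy group is too small, and deprotonation at C8 instead of the C7 methyl can divert material with loss of silanol. Fallback with a larger steering group: from 10, TIPSOTf and 2,6-lutidine give methyl (2E,5S,6E)-9-(4-methoxybenzyloxy)-3,7-dimethyl-5-(triisopropylsilyloxy)nona-2,6-dienoate F1. LiOH hydrolysis gives the corresponding dienoic acid F2. The chloroenamine of step 8 converts it into the dienoyl chloride F3, and Et3N in refluxing toluene at high dilution gives the vinylketene F4 and from it the triisopropylsilyloxy bicyclic ketone F5. Olefination with 17 as in step 9 gives the triisopropylsilyloxy enoate F6, and Bu4NF brings the material back to the route at 19.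

2. Step 9. The stabilised, α-branched phosphonate anion may add too slowly to the cyclobutanone flanked by two substituted bridgeheads, or the alkoxide adduct may open the strained ring before elimination. Fallback by aldol addition and dehydration: from 15, the smaller and more nucleophilic lithium enolate of ethyl propanoate F7 (ethyl propanoate, LiN(i-Pr)2, THF, −78 °C) adds to the carbonyl to give the β-hydroxy ester F8. Dehydration with SOCl2 and pyridine in CH2Cl2 at 0 °C can only run towards C4, because C6 and C10 are bridgeheads, and returns the route to 18.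

3. Step 20. Facial discrimination may be poor if the oxazaborolidine does not clearly rank quaternary C11 above the C2=C3 alkene, so that both C1 epimers form. Fallback by separation and recycling: from 29, unselective Luche reduction (NaBH4, CeCl3·7H2O, MeOH, −78 °C) gives the epimer mixture 28. Chromatography separates 30 from the C1-epimeric allylic alcohol F9, which is re-oxidised with Dess–Martin periodinane to 29 and reduced again, so the material comes back to the route at 30.

Further compounds
F1 | step 8 | methyl (2E,5S,6E)-9-(4-methoxybenzyloxy)-3,7-dimethyl-5-(triisopropylsilyloxy)nona-2,6-dienoate | COC(=O)/C=C(\C)C[C@H](O[Si](C(C)C)(C(C)C)C(C)C)/C=C(\C)CCOCc1ccc(OC)cc1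
F2 | step 8 | (2E,5S,6E)-9-(4-methoxybenzyloxy)-3,7-dimethyl-5-(triisopropylsilyloxy)nona-2,6-dienoic acid | OC(=O)/C=C(\C)C[C@H](O[Si](C(C)C)(C(C)C)C(C)C)/C=C(\C)CCOCc1ccc(OC)cc1
F3 | step 8 | (2E,5S,6E)-9-(4-methoxybenzyloxy)-3,7-dimethyl-5-(triisopropylsilyloxy)nona-2,6-dienoyl chloride | ClC(=O)/C=C(\C)C[C@H](O[Si](C(C)C)(C(C)C)C(C)C)/C=C(\C)CCOCc1ccc(OC)cc1
F4 | step 8 | (5S,6E)-9-(4-methoxybenzyloxy)-7-methyl-3-methylidene-5-(triisopropylsilyloxy)nona-1,6-dien-1-one (vinylketene) | O=C=CC(=C)C[C@H](O[Si](C(C)C)(C(C)C)C(C)C)/C=C(\C)CCOCc1ccc(OC)cc1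
F5 | step 8 | (9S)-7-[2-(4-methoxybenzyloxy)ethyl]-7-methyl-2-methylidene-4-(triisopropylsilyloxy)bicyclo[3.1.1]heptan-6-one | O=C1[C@@H]2C(=C)C[C@H](O[Si](C(C)C)(C(C)C)C(C)C)[C@H]1[C@@]2(CCOCc3ccc(OC)cc3)C
F6 | step 8 | triisopropylsilyl analogue of 18 (exocyclic C5=C4 enoate, E/Z mixture) | CCOC(=O)C(C)=C1[C@@H]2C(=C)C[C@H](O[Si](C(C)C)(C(C)C)C(C)C)[C@H]1[C@@]2(CCOCc3ccc(OC)cc3)C
F7 | step 9 | lithium enolate of ethyl propanoate | CC=C([O-])OCC.[Li+]
F8 | step 9 | ethyl 2-(6-hydroxybicyclo[3.1.1]heptan-6-yl)propanoate from 15 (β-hydroxy ester; C4 and C5 configurations not controlled) | CCOC(=O)C(C)C1(O)[C@@H]2C(=C)C[C@H](O[Si](C)(C)C(C)(C)C)[C@H]1[C@@]2(CCOCc3ccc(OC)cc3)C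
F9 | step 20 | C1 epimer of 30 (hydroxyl on the C6 side) | O[C@H]1C=CC(C)(C)[C@H]2[C@@H]3[C@@H](C)C[C@H](O[Si](C)(C)C(C)(C)C)[C@H]2[C@@]31C
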